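**Retrosynthetic overview**
- The piperidine ring is never cyclised. It is carried as a pyridine and converted last by an Ir-catalysed asymmetric hydrogenation of the 3-acetoxy-2-methyl-6-alkylpyridinium salt, which sets C2, C3 and C6 (all-cis) in one step.
- The pyridyl acetate comes from the pyridinol and Ac2O; the saturated C14 chain comes from an alkyne (H2, Pd/C).
- The C6–chain bond is made by Sonogashira coupling of 6-iodo-2-methylpyridin-3-ol with tetradec-13-yn-2-one.
- The iodopyridinol comes from 2-methylpyridin-3-ol; the ynone comes from 11-bromoundec-1-yne and acetylacetone (alkylative deacetylation), the bromide from undec-10-yn-1-ol.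
- Ring order: one ring only, present from the start as the aromatic pyridine and dearomatised in the final step.

The ligand antipode that gives the (2R,3R,6S) series in Step 7 cannot be predicted and must be assigned experimentally.

**Step 1**
Reactants: 1, undec-10-yn-1-ol
Product: 2, 11-bromoundec-1-yne
Conditions: CBr4, PPh3, CH2Cl2, 0 °C to rt
Reagents that add atoms: carbon tetrabromide, BrC(Br)(Br)Br
Why: Appel reaction, in which the primary alcohol is activated as an alkoxyphosphonium and displaced by bromide (SN2) while the terminal alkyne is inert.

**Step 2**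
Reactants: 2, 11-bromoundec-1-yne; 3, pentane-2,4-dione (acetylacetone)
Product: 4, tetradec-13-yn-2-one
Conditions: K2CO3, NaI (cat.), EtOH, reflux, 24 h
Reagents that add atoms: none beyond the numbered reactants
Why: Alkylative deacetylation (acetylacetone as an acetone-enolate equivalent), in which C-alkylation of the diketone anion is followed in situ by retro-Claisen loss of ethyl acetate to give the methyl ketone, with the alkyne C–H too weakly acidic to interfere.

**Step 3**
Reactants: 5, 2-methylpyridin-3-ol
Product: 6, 6-iodo-2-methylpyridin-3-ol
Conditions: I2 (1.05 equiv), Na2CO3, H2O/THF, rt; then adjust to pH 6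
Reagents that add atoms: iodine, II
Why: Electrophilic aromatic iodination of the pyridinolate, where with C2 blocked by methyl the iodine enters at C6 (para to O⁻, α to N), the next-preferred site of 3-hydroxypyridines.

**Step 4**
Reactants: 6, 6-iodo-2-methylpyridin-3-ol; 4, tetradec-13-yn-2-one (1.15 equiv)
Product: 7, 14-(5-hydroxy-6-methylpyridin-2-yl)tetradec-13-yn-2-one
Conditions: PdCl2(PPh3)2 (3 mol %), CuI (5 mol %), Et3N, DMF, 50 °C, Ar
Reagents that add atoms: none
Why: Sonogashira coupling, in which the 2-iodopyridine undergoes fast oxidative addition and the ketone and free OH are tolerated (the OH is para to the alkyne, so furopyridine cyclisation is impossible).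

**Step 5**
Reactants: 7, 14-(5-hydroxy-6-methylpyridin-2-yl)tetradec-13-yn-2-one
Product: 8, 14-(5-hydroxy-6-methylpyridin-2-yl)tetradecan-2-one
Conditions: H2 (1 atm), 10 % Pd/C, EtOAc/MeOH, rt
Reagents that add atoms: none
Why: Heterogeneous catalytic hydrogenation of the alkyne to the alkane, with the neutral pyridine ring, the phenol and the dialkyl ketone untouched at 1 atm.

**Step 6**
Reactants: 8, 14-(5-hydroxy-6-methylpyridin-2-yl)tetradecan-2-one
Product: 9, 2-methyl-6-(13-oxotetradecyl)pyridin-3-yl acetate
Conditions: Ac2O (1.2 equiv), Et3N, DMAP (cat.), CH2Cl2, 0 °C to rt; quick non-basic work-up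
Reagents that add atoms: acetic anhydride, CC(=O)OC(C)=O
Why: DMAP-catalysed O-acylation of the pyridinol, which installs the target's ester early and blocks enol-to-piperidin-3-one tautomerisation during the ring reduction.

**Step 7**
Reactants: 9, 2-methyl-6-(13-oxotetradecyl)pyridin-3-yl acetate (as its hydrochloride)
Product: 10, (2R,3R,6S)-2-methyl-6-(13-oxotetradecyl)piperidin-3-yl acetate, (−)-3-O-acetylspectaline
Conditions: HCl (1.0 equiv, Et2O), evaporate; [Ir(cod)Cl]2 (2 mol %), SegPhos (4.4 mol %, whichever enantiomer gives 2R,3R,6S), H2 (50 bar), CH2Cl2/PhMe 1:1, 30 °C, 36 h; recrystallise 10·HCl to upgrade ee; then cold aq NaHCO3/CH2Cl2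
Reagents that add atoms: none
Why: Proposed new method: asymmetric ionic hydrogenation of an N–H 2,6-dialkyl-3-acyloxypyridinium, in which outer-sphere Ir–H hydride transfer to C4 gives a 1,4-dihydropyridine, the more basic non-acetoxylated enamine is protonated at C5 and the resulting C6 iminium is reduced under catalyst control (sets C6), then the remaining acetoxy-enamine equilibrates with its C2 iminium (OAc pseudoaxial to avoid A(1,2) strain with the 2-Me) and takes axial hydride at C2 anti to OAc and cis to H-6 (sets C3 and C2, all-cis), while the aprotic medium preserves the acetate and the acidic, base-free conditions leave the dialkyl ketone unreduced; the closest known reaction type is Ir–bisphosphine asymmetric hydrogenation of 2-alkyl and 2,3,6-trisubstituted pyridinium salts (hydrohalide or N-benzyl) to cis-piperidines, with heterogeneous all-cis hydrogenation of 6-alkyl-2-methylpyridin-3-ols as the racemic analogue.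

**Compound list**
1 | undec-10-yn-1-ol | C#CCCCCCCCCCO | starting material
2 | 11-bromoundec-1-yne | C#CCCCCCCCCCBr | intermediate
3 | pentane-2,4-dione | CC(=O)CC(C)=O | starting material
4 | tetradec-13-yn-2-one | CC(=O)CCCCCCCCCCC#C | intermediate
5 | 2-methylpyridin-3-ol | Cc1ncccc1O | starting material
6 | 6-iodo-2-methylpyridin-3-ol | Cc1nc(I)ccc1O | intermediate
7 | 14-(5-hydroxy-6-methylpyridin-2-yl)tetradec-13-yn-2-one | CC(=O)CCCCCCCCCCC#Cc1ccc(O)c(C)n1 | intermediate
8 | 14-(5-hydroxy-6-methylpyridin-2-yl)tetradecan-2-one | CC(=O)CCCCCCCCCCCCc1ccc(O)c(C)n1 | intermediate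
9 | 2-methyl-6-(13-oxotetradecyl)pyridin-3-yl acetate | CC(=O)CCCCCCCCCCCCc1ccc(OC(C)=O)c(C)n1 | intermediate
10 | (2R,3R,6S)-2-methyl-6-(13-oxotetradecyl)piperidin-3-yl acetate, (−)-3-O-acetylspectaline | CC(=O)CCCCCCCCCCCC[C@H]1CC[C@@H](OC(C)=O)[C@@H](C)N1 | target

**Totals**
Total step count: 7.
Longest linear sequence: 6 steps (Steps 1, 2, 4, 5, 6, 7 from undec-10-yn-1-ol); 5 steps from 2-methylpyridin-3-ol.

**Three steps most likely to fail, with fallbacks**
1. Step 7 (ee, incomplete reduction, or acetate loss on the activated pyridinium). Fallback: give up catalyst control. Hydrogenate pyridinol 8, with the ketone masked as a dioxolane, over Rh/Al2O3 or PtO2 in AcOH to racemic all-cis spectaline ketal. Then N-Boc protect and run a lipase kinetic-resolution acetylation (CAL-B, vinyl acetate), which by Kazlauskas' rule should acylate the (3R)-alcohol and give the target's acetate after acidic Boc/ketal removal. Classical resolution with dibenzoyltartaric acid is the alternative.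
2. Step 2 (O-alkylation, dialkylation, or incomplete retro-Claisen with an unactivated primary bromide). Fallback: a different disconnection for 4. Convert commercial 11-bromoundecanoic acid via its Weinreb amide and MeMgBr to 12-bromododecan-2-one, protect as the dioxolane, alkylate lithium acetylide·ethylenediamine in DMSO, and deketalise.
3. Step 4 (electron-rich, potentially chelating free pyridinol; Glaser dimerisation of 4). Fallback: replace the sp–sp2 coupling with a B-alkyl Suzuki–Miyaura coupling. Hydroborate the dioxolane of tetradec-13-en-2-one (from 11-bromoundec-1-ene by the Step 2 chemistry) with 9-BBN and couple with O-protected 6-iodo-2-methylpyridin-3-ol using Pd(dppf)Cl2. This gives the saturated chain directly and removes Step 5.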